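The numbers of this flask are assumed; the run is a simulation.

**Easy step.** Each impurity takes one free catalyst out for good, so I began with how impurity and substrate share that catalyst.

| setting | alpha | eta |
|---|---|---|
| substrate | 0.011 M | 0.011 M |
| gas | 1.5 mM (held) | 1.5 mM (held) |
| free catalyst | 5.5 µM | 5.5 µM |
| impurity | 4.3 µM | 6.4 µM |
| time | 30 min | 30 min |

    free catalyst + impurity → spent catalyst (k1 = 40400 /M/s)
    catalyst intermediate B → free catalyst + product (k2 = 759 /min)
    gas ⇌ reagent, rate k3*(csat - [reagent]) (k3 = 1.25 /min, csat = 1.5 mM)
    substrate + free catalyst → catalyst intermediate A (k4 = 12900 /M/s)
    reagent + catalyst intermediate A → catalyst intermediate B (k5 = 3.99 × 10⁵ /M/min)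

- which of these there is most of at the end, counted by the substrate in it, alpha (substrate / catalyst intermediate B / product / catalyst intermediate A)
- which of these there is most of at the end, counted by the substrate in it, eta (substrate / catalyst intermediate B / product / catalyst intermediate A)
- final amount of the leader among these, as a percentage of the substrate charged, in alpha
- final amount of the leader among these, as a percentage of the substrate charged, in eta

**Kill ratio.** Both rivals react with free catalyst, so c(free catalyst) cancelled when I divided their two rates. That left 3.13. I named it the kill ratio, the rate constant of impurity capture over that of substrate capture, the usual selectivity factor. It meant that the fraction of impurity left equals the fraction of substrate left raised to that power.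

**Where it stops.** In eta the impurity charge exceeded the catalyst charge, so the catalyst had to die with 14.1 % of the impurity left. Taking the root with the kill ratio gave 53.5 % of the substrate left in eta. In alpha the impurity charge fell short of the catalyst charge, so 1.20 µM of catalyst outlasted it.

**Alpha's clock.** In alpha, with substrate at its charge, capture was faster than reagent uptake on the intermediate at saturation, so I left capture out and put the reagent step and the release in series. With c(reagent) at saturation, I reckoned that each survivor turned at 335 /min, which gave 27.4 min for the substrate charge. I committed to product leading in alpha, close to complete, and to substrate leading in eta near 53.5 %.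

**Weak link.** That clock assumed saturation, but the flow of gas must carry the turnover, so I put c(reagent) nearer 1.18 mM. My reckoned turnover then came to 290 /min, and my reckoned time to 31.6 min. Against that, the doomed catalyst also works while it lasts, and at the start it outnumbered the survivors. I therefore expected alpha to finish shortly before 30 min, with a thin margin.

**The forecast.** It named product at 99.9 % in alpha and substrate at 53.7 % in eta. Its eta figure stood a little above mine. Of alpha it said “conversion finishes well within 30 min”, which is roomier than my clock.

**What ran.** The flasks gave product at 99.9 % in alpha and substrate at 53.8 % in eta. In alpha, product stood at 38.3 % after 6.00 min and 72.2 % after 15.0 min. By then substrate in alpha was at 27.8 %, which the kill ratio turns into 1.82 % of impurity left, and that flask held 1.82 %. In alpha, spent catalyst stayed near 78.2 % of the catalyst charged while the remaining substrate ran down to 0.0508 % at 30.0 min. A neighbour of alpha charged with 0.044 M of substrate had 52.3 % of it left at 30.0 min; the kill ratio gives 13.1 % of impurity left, and that flask held 13.2 %.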